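**Plan**

- Locants: the side chain is numbered from the ring, C1' (benzylic) to C17' (CH3); the alkene is C8'=C9' (Z) and the carbinol is C16' (S).
- Retrosynthesis: first the three O-protecting groups (two aryl MOM, one TBS) are removed; then both sp2–sp3 bonds of the alkene, C9'–C10' and C7'–C8', are cut, which leaves acetylene as C8'/C9'; then ring–C1' (aryl Grignard + 1,7-dibromoheptane) and C14'–C15' (chloropentyl Grignard + (S)-propylene oxide).
- Enabling feature: C8'=C9' is an unbranched cis-CH=CH with one H on each carbon and a primary CH2 (C7', C10') on either side, so it is the syn-adduct of acetylene; the benzene ring and C16' sit seven and six CH2 groups away and can be carried as inert ethers.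
- Forward: no ring is formed (the benzene ring is bought as 5-bromoresorcinol); the ring–C7' iodide (steps 1–3) and the C10'–C17' iodide (steps 4–6) are made separately; in one flask the ring-side chain is added as a cuprate across acetylene and the resulting (Z)-alkenylcopper is alkylated by the C10'–C17' iodide (step 7); global deprotection follows (step 8).
- Stereochemistry: C16' (S) comes from (S)-propylene oxide, opened at its CH2 so the stereocentre is never a reaction site; the Z geometry comes from syn-carbocupration and retentive alkylation.

Key step: step 7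

Remark: in step 7 both alkenyl groups on copper are taken to be transferable to carbon under the HMPA/P(OEt)3 conditions, so the cuprate is used in only slight excess over the chiral iodide.

**Step 1**
Reactants: 1 5-bromoresorcinol (5-bromobenzene-1,3-diol)
Product: 2 1-bromo-3,5-bis(methoxymethoxy)benzene
Conditions: MOMCl (2.5 equiv), i-Pr2NEt (3 equiv), CH2Cl2, 0 °C → rt
Reagents that add atoms: chloromethyl methyl ether (MOMCl), COCCl
Why: O-alkylation of both phenols by the reactive α-chloro ether under amine base (Williamson-type MOM protection) masks the acidic OH groups against the organomagnesium, organolithium and organocopper reagents to come and is removable by mild acid.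

**Step 2**
Reactants: 2 1-bromo-3,5-bis(methoxymethoxy)benzene; 3 1,7-dibromoheptane
Product: 5 1-(7-bromoheptyl)-3,5-bis(methoxymethoxy)benzene, via arylmagnesium bromide 4 (not isolated)
Conditions: Mg, THF, 50 °C; then added slowly to 3 (3 equiv), Li2CuCl4 (3 mol %), THF, −10 °C → rt
Reagents that add atoms: none
Why: Magnesium insertion into the aryl C–Br bond followed by Li2CuCl4-catalysed sp2–sp3 Grignard cross-coupling (Kochi-type) with a threefold excess of the symmetrical primary dibromide should give the mono-arylated bromide, the excess suppressing double coupling and the MOM acetals being inert to the Grignard reagent.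

**Step 3**
Reactants: 5 1-(7-bromoheptyl)-3,5-bis(methoxymethoxy)benzene
Product: 6 1-(7-iodoheptyl)-3,5-bis(methoxymethoxy)benzene
Conditions: NaI (3 equiv), acetone, reflux
Reagents that add atoms: sodium iodide, [Na+].[I-]
Why: Finkelstein exchange (SN2 at the primary carbon, driven by precipitation of NaBr) should give the iodide needed for clean iodine–lithium exchange.

**Step 4**
Reactants: 7 1-bromo-5-chloropentane; 8 (S)-propylene oxide [(S)-2-methyloxirane]
Product: 10 (S)-8-chlorooctan-2-ol, via 5-chloropentylmagnesium bromide 9 (not isolated)
Conditions: Mg, THF, 30 °C; then CuI (10 mol %), 8 (0.85 equiv), THF, −30 → 0 °C; aq NH4Cl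
Reagents that add atoms: none
Why: Magnesium inserts selectively into the C–Br bond of the bromochloride, and the CuI-catalysed SN2 opening of the epoxide by the Grignard reagent occurs at the unsubstituted CH2, so the C–O bond of the stereocentre is never broken and the (S) configuration of the epoxide becomes the (S)-carbinol C16'.

**Step 5**
Reactants: 10 (S)-8-chlorooctan-2-ol
Product: 11 (S)-tert-butyl[(8-chlorooctan-2-yl)oxy]dimethylsilane
Conditions: TBSCl (1.2 equiv), imidazole (2.5 equiv), DMF, rt
Reagents that add atoms: tert-butyldimethylsilyl chloride (TBSCl), CC(C)(C)[Si](C)(C)Cl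
Why: Standard imidazole-promoted silylation of the secondary alcohol masks it for the organocopper step without touching the stereocentre or the primary chloride.

**Step 6**
Reactants: 11 (S)-tert-butyl[(8-chlorooctan-2-yl)oxy]dimethylsilane
Product: 12 (S)-tert-butyl[(8-iodooctan-2-yl)oxy]dimethylsilane
Conditions: NaI (3 equiv), NaHCO3 (0.1 equiv), 2-butanone, reflux
Reagents that add atoms: sodium iodide, [Na+].[I-]
Why: Finkelstein exchange of the primary chloride in refluxing 2-butanone should give the more reactive primary iodide needed to alkylate an alkenylcopper, the bicarbonate buffer keeping the silyl ether intact.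

**Step 7**
Reactants: 6 1-(7-iodoheptyl)-3,5-bis(methoxymethoxy)benzene (1.2 equiv); 13 acetylene (1.2 equiv); 12 (S)-tert-butyl[(8-iodooctan-2-yl)oxy]dimethylsilane (1.0 equiv)
Product: 18 tert-butyl({(2S,9Z)-17-[3,5-bis(methoxymethoxy)phenyl]heptadec-9-en-2-yl}oxy)dimethylsilane, via alkyllithium 14 (not isolated), via lithium dialkylcuprate 15 (not isolated), via lithium bis(Z-alkenyl)cuprate 16 (not isolated), via Z-alkenylcopper 17 (not isolated)
Conditions: 6, t-BuLi (2.4 equiv), Et2O/pentane, −78 °C; CuBr·SMe2 (0.6 equiv), −78 → −40 °C; HC≡CH (metered gas), −50 → −25 °C; then 12, HMPA, P(OEt)3, THF, −40 °C → rt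
Reagents that add atoms: none
Why: Iodine–lithium exchange on 6 gives the primary alkyllithium 14, which with half an equivalent of CuBr·SMe2 forms the Gilman cuprate 15; each C–Cu bond of 15 then adds syn across one molecule of acetylene (π-complexation, then four-centre carbometalation) to give the dialkenylcuprate 16, and 16 and then the residual alkenylcopper 17 substitute the primary iodide 12 (SN2-type oxidative addition at the CH2–I carbon to a trivalent copper species, then reductive elimination with retention at the sp2 carbon), which creates the C9'–C10' bond. The closest known reaction type is the carbocupration of acetylene by lithium dialkylcuprates followed by alkylation of the (Z)-alkenylcuprate with a primary alkyl iodide in THF/HMPA/P(OEt)3, a Normant-type carbocupration long used as a one-flask entry to (Z)-disubstituted alkenes such as lepidopteran pheromones. No ring is closed. No stereocentre is created; the only new stereo element, the C8'=C9' geometry, is fixed as Z by the strictly syn addition to the alkyne and the retentive coupling, and the remote silyl-protected C16' centre is untouched. The step needs a single insertion of acetylene (no second insertion to dienylcopper species, no acetylide formation), which the low temperature, the ether solvent and a metered volume of gas should secure, and it needs C-alkylation without elimination, which the unhindered primary iodide (five CH2 groups between the reacting carbon and the silyloxy carbon) together with HMPA and P(OEt)3 should secure. Ortho-lithiation of the bis-MOM ring by 14 should be avoided by keeping 14 at −78 °C and transmetalating to copper at once.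

**Step 8**
Reactants: 18 tert-butyl({(2S,9Z)-17-[3,5-bis(methoxymethoxy)phenyl]heptadec-9-en-2-yl}oxy)dimethylsilane
Product: 19 Hansfordiol E, 5-[(8Z,16S)-16-hydroxyheptadec-8-en-1-yl]benzene-1,3-diol
Conditions: HCl (0.5 M in MeOH), 40 °C
Reagents that add atoms: none
Why: Acid-catalysed methanolysis (transacetalisation of both aryl MOM ethers to dimethoxymethane and solvolysis of the secondary TBS ether) should free all three hydroxyl groups in one operation without affecting the isolated Z-alkene or the C16' stereocentre.

**Compound list**

1 | 5-bromoresorcinol (5-bromobenzene-1,3-diol) | Oc1cc(O)cc(Br)c1 | starting material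
2 | 1-bromo-3,5-bis(methoxymethoxy)benzene | COCOc1cc(Br)cc(OCOC)c1 | intermediate
3 | 1,7-dibromoheptane | BrCCCCCCCBr | starting material
4 | [3,5-bis(methoxymethoxy)phenyl]magnesium bromide | COCOc1cc([Mg]Br)cc(OCOC)c1 | intermediate
5 | 1-(7-bromoheptyl)-3,5-bis(methoxymethoxy)benzene | COCOc1cc(CCCCCCCBr)cc(OCOC)c1 | intermediate
6 | 1-(7-iodoheptyl)-3,5-bis(methoxymethoxy)benzene | COCOc1cc(CCCCCCCI)cc(OCOC)c1 | intermediate
7 | 1-bromo-5-chloropentane | ClCCCCCBr | starting material
8 | (S)-propylene oxide [(S)-2-methyloxirane] | C[C@H]1CO1 | starting material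
9 | (5-chloropentyl)magnesium bromide | ClCCCCC[Mg]Br | intermediate
10 | (S)-8-chlorooctan-2-ol | C[C@H](O)CCCCCCCl | intermediate
11 | (S)-tert-butyl[(8-chlorooctan-2-yl)oxy]dimethylsilane | C[C@H](O[Si](C)(C)C(C)(C)C)CCCCCCCl | intermediate
12 | (S)-tert-butyl[(8-iodooctan-2-yl)oxy]dimethylsilane | C[C@H](O[Si](C)(C)C(C)(C)C)CCCCCCI | intermediate
13 | acetylene | C#C | starting material
14 | {7-[3,5-bis(methoxymethoxy)phenyl]heptyl}lithium | [Li]CCCCCCCc1cc(OCOC)cc(OCOC)c1 | intermediate
15 | lithium bis{7-[3,5-bis(methoxymethoxy)phenyl]heptyl}cuprate | [Li+].COCOc1cc(OCOC)cc(CCCCCCC[Cu-]CCCCCCCc2cc(OCOC)cc(OCOC)c2)c1 | intermediate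
16 | lithium bis{(Z)-9-[3,5-bis(methoxymethoxy)phenyl]non-1-en-1-yl}cuprate | [Li+].COCOc1cc(OCOC)cc(CCCCCCC/C=C\[Cu-]/C=C\CCCCCCCc2cc(OCOC)cc(OCOC)c2)c1 | intermediate
17 | {(Z)-9-[3,5-bis(methoxymethoxy)phenyl]non-1-en-1-yl}copper | COCOc1cc(OCOC)cc(CCCCCCC/C=C\[Cu])c1 | intermediate
18 | tert-butyl({(2S,9Z)-17-[3,5-bis(methoxymethoxy)phenyl]heptadec-9-en-2-yl}oxy)dimethylsilane | C[C@H](O[Si](C)(C)C(C)(C)C)CCCCCC/C=C\CCCCCCCc1cc(OCOC)cc(OCOC)c1 | intermediate
19 | Hansfordiol E, 5-[(8Z,16S)-16-hydroxyheptadec-8-en-1-yl]benzene-1,3-diol | C[C@H](O)CCCCCC/C=C\CCCCCCCc1cc(O)cc(O)c1 | target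

**Step count and risks**

Total step count: 8. Longest linear sequence: 5 steps (1, 2, 3, 7, 8); the branch of steps 4–6 joins in step 7.

Steps most likely to fail:

1. Step 7. What may go wrong: a second insertion of acetylene into the alkenylcuprate (oligomerisation to dienylcopper species), ortho-lithiation of the bis-MOM ring by the alkyllithium before transmetalation, or slow sp2–sp3 alkylation with thermal decay and homocoupling of the alkenylcopper. Fallback (stepwise acetylide route with syn semi-hydrogenation): it sets out from bromide 5 and iodide 12 and comes back to the route at 18. Bromide 5 is treated with LiC≡CH·H2NCH2CH2NH2 in DMSO at rt to give the terminal alkyne 1,3-bis(methoxymethoxy)-5-(non-8-yn-1-yl)benzene F1. Deprotonation with n-BuLi in THF at −78 °C gives its lithium acetylide F2, which is alkylated with 12 in THF/DMPU (−78 °C → rt); this forms the C9'–C10' bond and gives the internal alkyne tert-butyl({(2S)-17-[3,5-bis(methoxymethoxy)phenyl]heptadec-9-yn-2-yl}oxy)dimethylsilane F3. Semi-hydrogenation of F3 (H2, 1 atm, Pd/CaCO3 poisoned with Pb(OAc)2, quinoline, hexane/EtOAc; Lindlar reduction) should then deliver 18 by syn addition of hydrogen.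

2. Step 2. What may go wrong: double arylation of the dibromide, biaryl homocoupling of the Grignard reagent, or incomplete magnesium insertion into the electron-rich aryl bromide. Fallback (sp–sp2 coupling, then saturation): it sets out from 2 and comes back to the route at 6, bypassing 5 and step 3. Sonogashira coupling of 2 with commercial hept-6-yn-1-ol (Pd(PPh3)2Cl2, CuI, Et3N, 70 °C) gives 7-[3,5-bis(methoxymethoxy)phenyl]hept-6-yn-1-ol F4. Hydrogenation (H2, Pd/C, EtOAc) gives 7-[3,5-bis(methoxymethoxy)phenyl]heptan-1-ol F5, and Appel-type iodination (I2, PPh3, imidazole, CH2Cl2, 0 °C) gives 6.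

3. Step 8. What may go wrong: capture of the methoxymethyl cation by the freed, strongly nucleophilic resorcinol ring (C-hydroxymethylation and methylene bridging), or acid-promoted migration of the alkene. Fallback (two-stage orthogonal deprotection with a cation scavenger): it sets out from 18 and comes back to the route at 19. Bu4NF in THF at rt removes the silyl ether to give (2S,9Z)-17-[3,5-bis(methoxymethoxy)phenyl]heptadec-9-en-2-ol F6. The two MOM groups are then cleaved with ZnBr2 and n-PrSH in CH2Cl2 at 0 °C, the thiol trapping the methoxymethyl cation as a monothioacetal before it can attack the ring, to give 19.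

**Further compounds**

F1 | step 7 | 1,3-bis(methoxymethoxy)-5-(non-8-yn-1-yl)benzene | COCOc1cc(CCCCCCCC#C)cc(OCOC)c1
F2 | step 7 | {9-[3,5-bis(methoxymethoxy)phenyl]non-1-yn-1-yl}lithium | [Li]C#CCCCCCCCc1cc(OCOC)cc(OCOC)c1
F3 | step 7 | tert-butyl({(2S)-17-[3,5-bis(methoxymethoxy)phenyl]heptadec-9-yn-2-yl}oxy)dimethylsilane | C[C@H](O[Si](C)(C)C(C)(C)C)CCCCCCC#CCCCCCCCc1cc(OCOC)cc(OCOC)c1
F4 | step 2 | 7-[3,5-bis(methoxymethoxy)phenyl]hept-6-yn-1-ol | OCCCCCC#Cc1cc(OCOC)cc(OCOC)c1
F5 | step 2 | 7-[3,5-bis(methoxymethoxy)phenyl]heptan-1-ol | OCCCCCCCc1cc(OCOC)cc(OCOC)c1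
F6 | step 8 | (2S,9Z)-17-[3,5-bis(methoxymethoxy)phenyl]heptadec-9-en-2-ol | C[C@H](O)CCCCCC/C=C\CCCCCCCc1cc(OCOC)cc(OCOC)c1
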